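**Plan**

1. Cuts: (i) C11'–C12' (alkylzinc + alkenyl iodide); (ii) the cyclohexene bonds C12–C14' and C15–C15' (Diels–Alder of a unit-1 diene with methyl vinyl ketone); (iii) in the 7-methylene decalin (unit 1) the bonds C5–C10 and C6–C7 together, back to an acyclic dialdehyde; (iv) C1–C10 (B-alkyl Suzuki); the 8'(17')-ene decalin (unit 2) goes back to an epoxy-farnesyl acetate.
2. Enabling feature: in ring B of unit 1 the methylene-bearing C7 is 1,3 to the ring-fusion carbon C5, so C7 is a latent aldol carbinol for a C6 enolate generated by radical addition to a C5=C6–C=O acceptor. C10 (quaternary, CH3) is a latent tertiary radical of a C10=CH2 alkene. C9 carries two CH2 groups (C8 in ring B, C11 in the chain) that can be made identical (two CH2CHO arms). The axial C19 methyl is 1,3 to C6, so a temporary C19–O–C(=O)–C6 lactone ties C4 to the acceptor.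
3. Forward: lactone 8 (C2–C6, C18, C19) + triflate 13 (C7–C12, C20) → Suzuki → bicyclization closes ring A, then ring B → lactone removed, C7=CH2 and side-chain diene made → cyclohexene → alkenyl iodide → union with iodide 42 → ester cleavage.
4. Stereochemistry: C4 from (S)-malate by two Fráter–Seebach alkylations; C5, C10, C9 relayed from C4 in the key step (lactone tether, chair transition states, desymmetrization of C9); C12/C14' by a chiral oxazaborolidinium Lewis acid (endo); C3' of a Sharpless epoxide sets C4', C5', C9', C10'; (E)-C12'=C13' by alkyne carboalumination.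

Key step: step 12

Remark: labdane numbering is used for each decalin (C18 = carboxyl carbon and C19 = methyl on C4, C20 = methyl on C10, primes for unit 2; cyclohexene ring = C12, C13, C14, C15, C15', C14'; α/β for unit 1 as in the normal labdane series), and the facial rule of the first Fráter–Seebach alkylation of malate is assumed to hold for the second.

**Route**

Step 1
Reactants: 1 dimethyl (S)-malate
Product: 2 dimethyl (2S,3R)-3-[(benzyloxy)methyl]-2-hydroxybutanedioate
Conditions: LiN(SiMe3)2 (2.2 equiv), THF, −78 °C; BnOCH2Cl, −78 → −20 °C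
Reagents that add atoms: benzyl chloromethyl ether, ClCOCc1ccccc1
Why: Fráter–Seebach alkylation of the chelated lithium alkoxide–enolate, in which the electrophile should enter anti to the C2 substituent of the chelate and so set C3.

Step 2
Reactants: 2 dimethyl (2S,3R)-3-[(benzyloxy)methyl]-2-hydroxybutanedioate
Product: 3 dimethyl (2S,3S)-3-[(benzyloxy)methyl]-2-hydroxy-3-(prop-2-en-1-yl)butanedioate
Conditions: LiN(SiMe3)2 (2.2 equiv), THF, −78 °C; allyl bromide, −78 → 0 °C
Reagents that add atoms: allyl bromide, C=CCBr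
Why: second Fráter–Seebach alkylation with the same facial preference should give the quaternary carbon (future C4), its configuration being fixed by the order in which the two groups are introduced.

Step 3
Reactants: 3 dimethyl (2S,3S)-3-[(benzyloxy)methyl]-2-hydroxy-3-(prop-2-en-1-yl)butanedioate
Product: 4 (2S,3S)-3-[(benzyloxy)methyl]-2-hydroxy-3-(methoxycarbonyl)hex-5-enoic acid
Conditions: LiOH (1.05 equiv), THF/H2O, 0 °C; then aq. HCl
Reagents that add atoms: lithium hydroxide, [Li+].[OH-]
Why: chemoselective saponification, the activated and unhindered α-hydroxy ester reacting before the neopentyl ester on the quaternary carbon.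

Step 4
Reactants: 4 (2S,3S)-3-[(benzyloxy)methyl]-2-hydroxy-3-(methoxycarbonyl)hex-5-enoic acid
Product: 5 methyl (2S)-2-[(benzyloxy)methyl]-2-formylpent-4-enoate
Conditions: Pb(OAc)4, CH2Cl2, 0 °C → rt
Reagents that add atoms: none
Why: oxidative decarboxylation of an α-hydroxy acid to the aldehyde; the malate carbinol carbon becomes the formyl group (future C5) on a non-enolizable quaternary centre.

Step 5
Reactants: 5 methyl (2S)-2-[(benzyloxy)methyl]-2-formylpent-4-enoate
Product: 6 dimethyl (2Z,4R)-4-[(benzyloxy)methyl]-4-(prop-2-en-1-yl)pent-2-enedioate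
Conditions: (CF3CH2O)2P(O)CH2CO2Me, KN(SiMe3)2, 18-crown-6, THF, −78 °C
Reagents that add atoms: methyl bis(2,2,2-trifluoroethyl)phosphonoacetate, COC(=O)CP(=O)(OCC(F)(F)F)OCC(F)(F)F
Why: Still–Gennari olefination should give the (Z)-enoate needed for lactonization (C5=C6 with the future helper carbonyl on C6).

Step 6
Reactants: 6 dimethyl (2Z,4R)-4-[(benzyloxy)methyl]-4-(prop-2-en-1-yl)pent-2-enedioate
Product: 8 methyl (3R)-6-oxo-3-(prop-2-en-1-yl)-3,6-dihydro-2H-pyran-3-carboxylate, via hydroxy Z-enoate 7 (not isolated)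
Conditions: BCl3, CH2Cl2, −78 → 0 °C; MeOH quench; pyridinium p-toluenesulfonate, toluene, 60 °C
Reagents that add atoms: none
Why: Lewis-acid debenzylation followed by lactonization of the (Z)-δ-hydroxy enoate installs the temporary C19–O–C(=O)–C6 ring (only the conjugated ester can form a six-membered lactone).

Step 7
Reactants: 9 cyclopent-3-ene-1-carboxylic acid
Product: 10 1-(cyclopent-3-en-1-yl)ethan-1-one
Conditions: MeLi (2.2 equiv), Et2O, 0 °C → rt; aq. NH4Cl
Reagents that add atoms: methyllithium, [Li]C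
Why: addition of methyllithium to the lithium carboxylate gives the methyl ketone after hydrolysis of the geminal dialkoxide.

Step 8
Reactants: 10 1-(cyclopent-3-en-1-yl)ethan-1-one
Product: 11 1-(cyclopent-3-en-1-yl)ethenyl trifluoromethanesulfonate
Conditions: KN(SiMe3)2, THF, −78 °C; PhNTf2
Reagents that add atoms: N-phenylbis(trifluoromethanesulfonimide), O=S(=O)(N(c1ccccc1)S(=O)(=O)C(F)(F)F)C(F)(F)F
Why: kinetic deprotonation at the methyl group and O-triflation give the terminal enol triflate (future C10=CH2).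

Step 9
Reactants: 11 1-(cyclopent-3-en-1-yl)ethenyl trifluoromethanesulfonate
Product: 13 3-(2,2-dimethoxyethyl)-5,5-dimethoxypent-1-en-2-yl trifluoromethanesulfonate, via dialdehyde triflate 12 (not isolated)
Conditions: O3 (1 equiv, indicator end point), CH2Cl2/MeOH, −78 °C; Me2S; then HC(OMe)3, p-toluenesulfonic acid (cat.), MeOH, rt
Reagents that add atoms: ozone, O=[O+][O-]; trimethyl orthoformate, COC(OC)OC; methanol, CO
Why: ozonolysis should take the electron-rich cyclopentene in preference to the electron-poor enol triflate, and acetalization stores the two identical CH2CHO arms on C9.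

Step 10
Reactants: 8 methyl (3R)-6-oxo-3-(prop-2-en-1-yl)-3,6-dihydro-2H-pyran-3-carboxylate; 13 3-(2,2-dimethoxyethyl)-5,5-dimethoxypent-1-en-2-yl trifluoromethanesulfonate
Product: 15 methyl (3R)-3-[5-(2,2-dimethoxyethyl)-7,7-dimethoxy-4-methylideneheptyl]-6-oxo-3,6-dihydro-2H-pyran-3-carboxylate, via B-alkyl-9-BBN 14 (not isolated)
Conditions: 8, 9-BBN, THF, 0 °C → rt; then 13, Pd(dppf)Cl2 (5 mol %), AsPh3, K3PO4 (aq), DMF, rt
Reagents that add atoms: none
Why: chemoselective hydroboration of the terminal allyl group and B-alkyl Suzuki–Miyaura coupling with the alkenyl triflate forge C1–C10 and create the 1,1-disubstituted C10=CH2 alkene.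

Step 11
Reactants: 15 methyl (3R)-3-[5-(2,2-dimethoxyethyl)-7,7-dimethoxy-4-methylideneheptyl]-6-oxo-3,6-dihydro-2H-pyran-3-carboxylate
Product: 16 methyl (3R)-3-[4-methylidene-7-oxo-5-(2-oxoethyl)heptyl]-6-oxo-3,6-dihydro-2H-pyran-3-carboxylate
Conditions: pyridinium p-toluenesulfonate, acetone/H2O, 50 °C
Reagents that add atoms: water, O
Why: mild acetal hydrolysis unmasks the two aldehydes without isomerizing the 1,1-disubstituted alkene.

Step 12
Reactants: 16 methyl (3R)-3-[4-methylidene-7-oxo-5-(2-oxoethyl)heptyl]-6-oxo-3,6-dihydro-2H-pyran-3-carboxylate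
Product: 19 tricyclic hydroxy lactone aldehyde (unit-1 trans-decalin: 5α-H; 10β-CH3; 4α-CO2Me; C19–O–C(=O)–C6β lactone bridge; 7-OH; 9β-CH2CHO), via tertiary C10 radical 17 (not isolated), via lactone iron enolate 18 (not isolated)
Conditions: Fe(acac)3 (0.5 equiv), PhSiH3 (2.5 equiv), EtOH/THF (1:1, 0.01 M), 23 °C, argon
Reagents that add atoms: none
Why: Proposed new method: an iron hydride made from Fe(acac)3 and PhSiH3 transfers a hydrogen atom to the electron-neutral C10=CH2 alkene; the tertiary radical 17 adds 6-exo-trig to C5, the β-carbon of the unsaturated lactone (ring A), and the α-acyl radical is reduced by divalent iron to the ferric enolate 18, which closes ring B by a 6-(enolexo)-exo-trig aldol addition of C6 to one of the two CH2CHO arms (C7). The closest known reaction type is the hydrogen-atom-transfer-initiated radical–polar crossover (Giese/aldol) annulation and polycyclization of unsaturated carbonyl compounds. C5: the radical can only reach the lactone face syn to the C3 tether, giving a cis-fused lactone with H5 cis to the C4 ester and anti to C19, so the C4/C5 relation of the target is relayed from the single stereocentre C4. C10: a chair transition state with the branched C9 substituent equatorial and the methyl axial should give the trans C5/C10 relation, hence a trans-decalin after the aldol. C9: of the two identical arms, the one that closes the ring-B chair with the other arm equatorial (cis to the C10 methyl) should react, and aldol reversibility lets this settle; C6 is fixed by the lactone bridge and C7 is left unassigned because it is oxidised in step 14. The selectivities needed are hydrogen-atom transfer to the 1,1-disubstituted alkene and not to the electron-poor lactone alkene (polarity match), and carbon–carbon capture of the enolate before protonation (six-membered intramolecular aldol against solvent protonation).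

Step 13
Reactants: 19 tricyclic hydroxy lactone aldehyde
Product: 20 tricyclic hydroxy lactone enal (as 19; 9β-CH2CH=C(CH3)CHO; E)
Conditions: Ph3P=C(CH3)CHO (1.1 equiv), toluene, 90 °C
Reagents that add atoms: 2-(triphenylphosphoranylidene)propanal, CC(C=O)=P(c1ccccc1)(c1ccccc1)c1ccccc1
Why: Wittig reaction of a stabilized ylide with the only aldehyde should give the (E)-2-methyl enal (C12=C13, C14), the free secondary alcohol being tolerated.

Step 14
Reactants: 20 tricyclic hydroxy lactone enal
Product: 21 tricyclic β-keto lactone enal (as 20; 7-oxo)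
Conditions: Dess–Martin periodinane, NaHCO3, CH2Cl2, 0 °C → rt
Reagents that add atoms: none
Why: Dess–Martin oxidation of the C7 carbinol to the ketone erases the C7 stereocentre and makes the lactone carbonyl on C6 a β-keto acyl group ready for removal.

Step 15
Reactants: 21 tricyclic β-keto lactone enal
Product: 23 hydroxy keto enal (unit-1 decalin: 7-oxo; C6 = CH2; 19-OH; 4α-CO2Me), via β-keto acid 22 (not isolated)
Conditions: LiOH, THF/H2O, 0 °C; then 1 M HCl, 40 °C
Reagents that add atoms: none
Why: saponification of the δ-lactone and decarboxylation of the resulting β-keto acid remove the activating carbonyl from C6 and release C19 as a primary alcohol, the hindered C18 methyl ester being untouched.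

Step 16
Reactants: 23 hydroxy keto enal
Product: 24 iodo keto enal (as 23; 19-I)
Conditions: I2, PPh3, imidazole, toluene, 80 °C
Reagents that add atoms: iodine, II
Why: Appel-type iodination converts the neopentyl primary alcohol into the iodide without touching the ketone or the enal.

Step 17
Reactants: 24 iodo keto enal
Product: 25 keto enal (unit-1 decalin: 7-oxo; 4β-CH3; 4α-CO2Me; 9β-CH2CH=C(CH3)CHO)
Conditions: Bu3SnH, azobisisobutyronitrile (cat.), benzene, 80 °C
Reagents that add atoms: none
Why: radical dehalogenation turns C19 into the axial methyl group, done before C7 carries an alkene so that the C19 radical has no 5-exo acceptor.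

Step 18
Reactants: 25 keto enal
Product: 26 methyl (1R,4aR,5S,8aR)-1,4a-dimethyl-7-methylidene-5-[(2E)-3-methylpenta-2,4-dien-1-yl]decahydronaphthalene-1-carboxylate
Conditions: Ph3PCH3Br (4 equiv), KOtBu, THF, 0 °C → rt
Reagents that add atoms: methyltriphenylphosphonium bromide, C[P+](c1ccccc1)(c1ccccc1)c1ccccc1.[Br-]
Why: double Wittig methylenation converts the C7 ketone into the exocyclic methylene and the enal into the (E)-1,3-diene in one operation.

Step 19
Reactants: 26 unit-1 triene ester
Product: 27 cyclohexenyl methyl ketone (cis-disubstituted cyclohexene; C12 S; C14' S; acetyl on C14')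
Conditions: methyl vinyl ketone (3 equiv), 3,3-diphenyl-1-(2-methylphenyl)tetrahydro-1H,3H-pyrrolo[1,2-c][1,3,2]oxazaborole·HNTf2 (20 mol %, using the enantiomer that gives 27), CH2Cl2, −78 → −40 °C
Reagents that add atoms: but-3-en-2-one, CC(=O)C=C
Why: Lewis-acid-catalysed Diels–Alder reaction in which the unsubstituted diene terminus C15 should bond to the enone β-carbon ("ortho" adduct), the endo transition state gives the cis C12/C14' relation, and the chiral oxazaborolidinium (enantiomer chosen by the α-C–H···O binding model so that the Re face of the enone α-carbon is attacked) should set the absolute configuration.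

Step 20
Reactants: 27 cyclohexenyl methyl ketone
Product: 29 terminal alkyne (as 27; C14'–C≡CH), via enol phosphate 28 (not isolated)
Conditions: LiN(iPr)2 (1.05 equiv), THF, −78 °C; ClP(O)(OEt)2; LiN(iPr)2 (2.3 equiv), −78 °C → rt
Reagents that add atoms: none
Why: kinetic enolization at the methyl group, O-phosphorylation and base-induced elimination convert the methyl ketone into the alkyne without enolizing towards C14'.

Step 21
Reactants: 29 terminal alkyne
Product: 31 (E)-alkenyl iodide (as 27; C14'–C(CH3)=CH–I), via alkenylalane 30 (not isolated)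
Conditions: Me3Al (3 equiv), Cp2ZrCl2 (0.3 equiv), H2O (1 equiv), CH2Cl2, −20 °C; then I2, THF, −30 °C
Reagents that add atoms: trimethylaluminium, C[Al](C)C; iodine, II
Why: zirconium-catalysed syn-carboalumination places the methyl on C13' and aluminium on C12', and iodinolysis with retention gives the (E)-trisubstituted alkenyl iodide.

Step 22
Reactants: 32 (2E,6E)-farnesyl acetate
Product: 33 (2E,6E,10E)-12-hydroxy-3,7,11-trimethyldodeca-2,6,10-trien-1-yl acetate
Conditions: SeO2 (0.3 equiv), t-BuOOH, salicylic acid (0.1 equiv), CH2Cl2, 0 °C → rt; then NaBH4, MeOH, 0 °C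
Reagents that add atoms: tert-butyl hydroperoxide, CC(C)(C)OO
Why: selenium dioxide allylic oxidation (ene reaction, then [2,3]-shift) should hydroxylate the (E)-methyl of the terminal, most electron-rich alkene.

Step 23
Reactants: 33 (2E,6E,10E)-12-hydroxy-3,7,11-trimethyldodeca-2,6,10-trien-1-yl acetate
Product: 34 (2E,6E)-9-[(2R,3R)-3-(hydroxymethyl)-3-methyloxiran-2-yl]-3,7-dimethylnona-2,6-dien-1-yl acetate
Conditions: Ti(OiPr)4 (10 mol %), D-(−)-diethyl tartrate (12 mol %), t-BuOOH, 4 Å molecular sieves, CH2Cl2, −20 °C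
Reagents that add atoms: tert-butyl hydroperoxide, CC(C)(C)OO
Why: Sharpless asymmetric epoxidation of the allylic alcohol; the D-tartrate should give the (2R,3R)-epoxy alcohol whose C3' centre later directs the fold into the unit-2 series.

Step 24
Reactants: 34 (2R,3R)-epoxy alcohol
Product: 35 (2E,6E)-9-[(2R,3R)-3-({[tert-butyl(dimethyl)silyl]oxy}methyl)-3-methyloxiran-2-yl]-3,7-dimethylnona-2,6-dien-1-yl acetate
Conditions: t-BuMe2SiCl, imidazole, DMF, rt
Reagents that add atoms: tert-butyldimethylsilyl chloride, CC(C)(C)[Si](C)(C)Cl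
Why: silylation makes the oxygen on the epoxide-bearing carbon a poor β-leaving group and a large substituent for the cyclization.

Step 25
Reactants: 35 silylated epoxy-farnesyl acetate
Product: 36 unit-2 decalin (11'-OAc; 8'(17')-methylidene; 3'-OH equatorial; 4'-CH3 axial; 4'-CH2OSi-t-BuMe2 equatorial; C5', C9', C10' as in the target)
Conditions: Cp2TiCl2 (2.2 equiv), Mn dust, THF, rt; then 1 M HCl
Reagents that add atoms: none
Why: titanocene-mediated radical epoxy-polyene cyclization, in which trivalent titanium opens the epoxide to the tertiary C4' radical, two 6-endo-trig closures through a chair–chair fold (C3' titanoxy and the larger CH2OSi group equatorial) set C4', C5', C10' and C9', and β-hydride loss from the C8' organotitanium gives the exocyclic alkene.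

Step 26
Reactants: 36 unit-2 decalin 3'-ol
Product: 37 3'-O-phenoxythiocarbonyl derivative of 36
Conditions: PhOC(S)Cl, pyridine, 4-(dimethylamino)pyridine (cat.), CH2Cl2, rt
Reagents that add atoms: O-phenyl chlorothionoformate, S=C(Cl)Oc1ccccc1
Why: thioacylation of the secondary alcohol prepares the Barton–McCombie deoxygenation.

Step 27
Reactants: 37 3'-O-phenoxythiocarbonyl derivative
Product: 38 unit-2 decalin (as 36; C3' = CH2)
Conditions: Bu3SnH, azobisisobutyronitrile (cat.), toluene, 100 °C
Reagents that add atoms: none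
Why: Barton–McCombie deoxygenation removes the hydroxyl that served only to direct the cyclization; the C3' radical is remote from the alkene.

Step 28
Reactants: 38 unit-2 decalin silyl ether
Product: 39 unit-2 acid (11'-OAc; 4'-CO2H equatorial)
Conditions: CrO3, H2SO4, acetone/H2O, 0 °C
Reagents that add atoms: chromium trioxide, O=[Cr](=O)=O; water, O
Why: Jones conditions cleave the primary silyl ether and oxidise the neopentyl alcohol to the acid in one operation.

Step 29
Reactants: 39 unit-2 acid
Product: 41 unit-2 hydroxy ester (11'-OH; 4'-CO2Me), via acetoxy methyl ester 40 (not isolated)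
Conditions: MeI, K2CO3, DMF, rt; then MeOH, rt
Reagents that add atoms: iodomethane, CI
Why: carboxylate O-alkylation followed by methanolysis of the unhindered primary acetate, the neopentyl methyl ester being inert.

Step 30
Reactants: 41 unit-2 hydroxy ester
Product: 42 unit-2 iodide (9'-CH2I; 8'(17')-methylidene; 4'-CO2Me)
Conditions: I2, PPh3, imidazole, CH2Cl2, 0 °C → rt
Reagents that add atoms: iodine, II
Why: Appel-type iodination of the primary alcohol.

Step 31
Reactants: 42 unit-2 iodide; 31 (E)-alkenyl iodide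
Product: 44 dimethyl ester of the target, via alkylzinc iodide 43 (not isolated)
Conditions: 42, Zn dust, LiCl, THF, 40 °C; then 31, Pd(OAc)2 (5 mol %), 2-dicyclohexylphosphino-2',6'-dimethoxybiphenyl (10 mol %), THF/NMP, rt
Reagents that add atoms: none
Why: zinc insertion into the primary iodide and Negishi sp3–sp2 coupling join C11' to C12' with retention of the (E)-alkene geometry, esters and 1,1-disubstituted alkenes being tolerated.

Step 32
Reactants: 44 dimethyl ester of the target
Product: 45 CNP0240573.1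
Conditions: n-PrSLi (6 equiv), HMPA, rt → 50 °C; then aq. HCl
Reagents that add atoms: none
Why: SN2 demethylation by thiolate cleaves both hindered neopentyl methyl esters at the methyl carbon under non-acidic conditions that should leave the exocyclic and trisubstituted alkenes in place.

**Compound list**

1 | dimethyl (S)-malate | COC(=O)C[C@H](O)C(=O)OC | starting material
2 | dimethyl (2S,3R)-3-[(benzyloxy)methyl]-2-hydroxybutanedioate | COC(=O)[C@@H](O)[C@@H](COCc1ccccc1)C(=O)OC | intermediate
3 | dimethyl (2S,3S)-3-[(benzyloxy)methyl]-2-hydroxy-3-(prop-2-en-1-yl)butanedioate | COC(=O)[C@@H](O)[C@](CC=C)(COCc1ccccc1)C(=O)OC | intermediate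
4 | (2S,3S)-3-[(benzyloxy)methyl]-2-hydroxy-3-(methoxycarbonyl)hex-5-enoic acid | OC(=O)[C@@H](O)[C@](CC=C)(COCc1ccccc1)C(=O)OC | intermediate
5 | methyl (2S)-2-[(benzyloxy)methyl]-2-formylpent-4-enoate | O=C[C@](CC=C)(COCc1ccccc1)C(=O)OC | intermediate
6 | dimethyl (2Z,4R)-4-[(benzyloxy)methyl]-4-(prop-2-en-1-yl)pent-2-enedioate | COC(=O)/C=C\[C@](CC=C)(COCc1ccccc1)C(=O)OC | intermediate
7 | dimethyl (2Z,4R)-4-(hydroxymethyl)-4-(prop-2-en-1-yl)pent-2-enedioate | COC(=O)/C=C\[C@](CC=C)(CO)C(=O)OC | intermediate
8 | methyl (3R)-6-oxo-3-(prop-2-en-1-yl)-3,6-dihydro-2H-pyran-3-carboxylate | C=CC[C@]1(C(=O)OC)COC(=O)C=C1 | intermediate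
9 | cyclopent-3-ene-1-carboxylic acid | OC(=O)C1CC=CC1 | starting material
10 | 1-(cyclopent-3-en-1-yl)ethan-1-one | CC(=O)C1CC=CC1 | intermediate
11 | 1-(cyclopent-3-en-1-yl)ethenyl trifluoromethanesulfonate | C=C(OS(=O)(=O)C(F)(F)F)C1CC=CC1 | intermediate
12 | 5-oxo-3-(2-oxoethyl)pent-1-en-2-yl trifluoromethanesulfonate | C=C(OS(=O)(=O)C(F)(F)F)C(CC=O)CC=O | intermediate
13 | 3-(2,2-dimethoxyethyl)-5,5-dimethoxypent-1-en-2-yl trifluoromethanesulfonate | C=C(OS(=O)(=O)C(F)(F)F)C(CC(OC)OC)CC(OC)OC | intermediate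
14 | methyl (3R)-3-[3-(9-borabicyclo[3.3.1]nonan-9-yl)propyl]-6-oxo-3,6-dihydro-2H-pyran-3-carboxylate | B1(C2CCCC1CCC2)CCC[C@]1(C(=O)OC)COC(=O)C=C1 | intermediate
15 | methyl (3R)-3-[5-(2,2-dimethoxyethyl)-7,7-dimethoxy-4-methylideneheptyl]-6-oxo-3,6-dihydro-2H-pyran-3-carboxylate | COC(OC)CC(CC(OC)OC)C(=C)CCC[C@]1(C(=O)OC)COC(=O)C=C1 | intermediate
16 | methyl (3R)-3-[4-methylidene-7-oxo-5-(2-oxoethyl)heptyl]-6-oxo-3,6-dihydro-2H-pyran-3-carboxylate | O=CCC(CC=O)C(=C)CCC[C@]1(C(=O)OC)COC(=O)C=C1 | intermediate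
17 | tertiary C10 radical formed from 16 by hydrogen-atom transfer to the methylidene carbon | O=CCC(CC=O)[C](C)CCC[C@]1(C(=O)OC)COC(=O)C=C1 | intermediate
18 | lactone enolate after closure of ring A (iron enolate, drawn as the anion) | O=CCC(CC=O)[C@@]1(C)CCC[C@@](COC2[O-])(C(=O)OC)[C@@H]1C=2 | intermediate
19 | tricyclic hydroxy lactone aldehyde: unit-1 trans-decalin, 5α-H, 10β-CH3, 4α-CO2Me, lactone bridge C19–O–C(=O)–C6β, 7-OH (either epimer), 9β-CH2CHO | OC1C[C@H](CC=O)[C@@]2(C)CCC[C@@](COC3=O)(C(=O)OC)[C@@H]2[C@@H]13 | intermediate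
20 | as 19 with 9β-[(2E)-3-methyl-4-oxobut-2-en-1-yl] | OC1C[C@H](C/C=C(\C)C=O)[C@@]2(C)CCC[C@@](COC3=O)(C(=O)OC)[C@@H]2[C@@H]13 | intermediate
21 | as 20 with 7-oxo (β-keto lactone) | O=C1C[C@H](C/C=C(\C)C=O)[C@@]2(C)CCC[C@@](COC3=O)(C(=O)OC)[C@@H]2[C@@H]13 | intermediate
22 | β-keto acid from lactone opening of 21 (6-CO2H, 7-oxo, 19-OH) | O=C1C[C@H](C/C=C(\C)C=O)[C@@]2(C)CCC[C@@](CO)(C(=O)OC)[C@@H]2C1C(=O)O | intermediate
23 | unit-1 decalin: 7-oxo, 4β-CH2OH, 4α-CO2Me, 9β-[(2E)-3-methyl-4-oxobut-2-en-1-yl] | O=C1C[C@H](C/C=C(\C)C=O)[C@@]2(C)CCC[C@@](CO)(C(=O)OC)[C@@H]2C1 | intermediate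
24 | as 23 with 4β-CH2I | O=C1C[C@H](C/C=C(\C)C=O)[C@@]2(C)CCC[C@@](CI)(C(=O)OC)[C@@H]2C1 | intermediate
25 | as 23 with 4β-CH3 | O=C1C[C@H](C/C=C(\C)C=O)[C@@]2(C)CCC[C@@](C)(C(=O)OC)[C@@H]2C1 | intermediate
26 | methyl (1R,4aR,5S,8aR)-1,4a-dimethyl-7-methylidene-5-[(2E)-3-methylpenta-2,4-dien-1-yl]decahydronaphthalene-1-carboxylate | C=C1C[C@H](C/C=C(\C)C=C)[C@@]2(C)CCC[C@@](C)(C(=O)OC)[C@@H]2C1 | intermediate
27 | unit-1 decalin ester carrying on C11 a cis-2-acetyl-6-methylcyclohex-5-enyl ring (C12 S, C14' S) | C=C1C[C@H](C[C@@H]2C(C)=CCC[C@@H]2C(C)=O)[C@@]2(C)CCC[C@@](C)(C(=O)OC)[C@@H]2C1 | intermediate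
28 | enol diethyl phosphate of 27 | C=C1C[C@H](C[C@@H]2C(C)=CCC[C@@H]2C(=C)OP(=O)(OCC)OCC)[C@@]2(C)CCC[C@@](C)(C(=O)OC)[C@@H]2C1 | intermediate
29 | as 27 with ethynyl on C14' | C=C1C[C@H](C[C@@H]2C(C)=CCC[C@@H]2C#C)[C@@]2(C)CCC[C@@](C)(C(=O)OC)[C@@H]2C1 | intermediate
30 | (E)-alkenyl(dimethyl)alane from 29 | C=C1C[C@H](C[C@@H]2C(C)=CCC[C@@H]2/C(C)=C/[Al](C)C)[C@@]2(C)CCC[C@@](C)(C(=O)OC)[C@@H]2C1 | intermediate
31 | as 27 with (E)-1-iodoprop-1-en-2-yl on C14' | C=C1C[C@H](C[C@@H]2C(C)=CCC[C@@H]2/C(C)=C/I)[C@@]2(C)CCC[C@@](C)(C(=O)OC)[C@@H]2C1 | intermediate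
32 | (2E,6E)-farnesyl acetate | CC(=O)OC/C=C(\C)CC/C=C(\C)CCC=C(C)C | starting material
33 | (2E,6E,10E)-12-hydroxy-3,7,11-trimethyldodeca-2,6,10-trien-1-yl acetate | CC(=O)OC/C=C(\C)CC/C=C(\C)CC/C=C(\C)CO | intermediate
34 | (2E,6E)-9-[(2R,3R)-3-(hydroxymethyl)-3-methyloxiran-2-yl]-3,7-dimethylnona-2,6-dien-1-yl acetate | CC(=O)OC/C=C(\C)CC/C=C(\C)CC[C@H]1O[C@]1(C)CO | intermediate
35 | tert-butyldimethylsilyl ether of 34 | CC(=O)OC/C=C(\C)CC/C=C(\C)CC[C@H]1O[C@]1(C)CO[Si](C)(C)C(C)(C)C | intermediate
36 | unit-2 trans-decalin: 9'-CH2OAc, 8'(17')-methylidene, 3'-OH equatorial (3'R), 4'-CH3 axial, 4'-CH2OSi-t-BuMe2 equatorial | CC(=O)OC[C@@H]1C(=C)CC[C@H]2[C@@]1(C)CC[C@@H](O)[C@]2(C)CO[Si](C)(C)C(C)(C)C | intermediate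
37 | 3'-O-(phenoxythiocarbonyl) derivative of 36 | CC(=O)OC[C@@H]1C(=C)CC[C@H]2[C@@]1(C)CC[C@@H](OC(=S)Oc3ccccc3)[C@]2(C)CO[Si](C)(C)C(C)(C)C | intermediate
38 | 3'-deoxy derivative of 36 | CC(=O)OC[C@@H]1C(=C)CC[C@H]2[C@@]1(C)CCC[C@]2(C)CO[Si](C)(C)C(C)(C)C | intermediate
39 | unit-2 acid: 9'-CH2OAc, 4'-CO2H equatorial | CC(=O)OC[C@@H]1C(=C)CC[C@H]2[C@@]1(C)CCC[C@]2(C)C(=O)O | intermediate
40 | methyl ester of 39 | CC(=O)OC[C@@H]1C(=C)CC[C@H]2[C@@]1(C)CCC[C@]2(C)C(=O)OC | intermediate
41 | unit-2 hydroxy ester: 9'-CH2OH, 4'-CO2Me | OC[C@@H]1C(=C)CC[C@H]2[C@@]1(C)CCC[C@]2(C)C(=O)OC | intermediate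
42 | unit-2 iodide: 9'-CH2I, 4'-CO2Me | IC[C@@H]1C(=C)CC[C@H]2[C@@]1(C)CCC[C@]2(C)C(=O)OC | intermediate
43 | alkylzinc iodide from 42 | I[Zn]C[C@@H]1C(=C)CC[C@H]2[C@@]1(C)CCC[C@]2(C)C(=O)OC | intermediate
44 | dimethyl ester of CNP0240573.1 | C=C1C[C@H](C[C@@H]2C(C)=CCC[C@@H]2/C(C)=C/C[C@@H]2C(=C)CC[C@H]3[C@@]2(C)CCC[C@]3(C)C(=O)OC)[C@@]2(C)CCC[C@@](C)(C(=O)OC)[C@@H]2C1 | intermediate
45 | CNP0240573.1 | C=C1C[C@H](C[C@@H]2C(C)=CCC[C@@H]2/C(C)=C/C[C@@H]2C(=C)CC[C@H]3[C@@]2(C)CCC[C@]3(C)C(=O)O)[C@@]2(C)CCC[C@@](C)(C(=O)O)[C@@H]2C1 | target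

**Count and risks**

Total step count: 32. Longest linear sequence: 20 steps (1–6, 10–21, 31, 32).

Steps most likely to fail:

1. Step 12 (Proposed new method). The ferric lactone enolate may be protonated by the solvent before the aldol closure, so that the cascade stops after ring A, or the aldol may not discriminate the two arms. Fallback by known reactions, setting out from 15: the same hydrogen-atom-transfer Giese cyclization (Fe(acac)3, PhSiH3, EtOH), run with the aldehydes still masked, should give the cis-fused bicyclic lactone bis-acetal F1. Enolization with LiN(SiMe3)2 and N-bromosuccinimide gives the α-bromo lactone F2, and pyridinium p-toluenesulfonate in aqueous acetone gives the bromo dialdehyde F3. SmI2 in THF at −78 °C then closes ring B by an intramolecular Reformatsky reaction, and the route is rejoined at 19.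

2. Step 25. The planar C4' radical may not place the silyloxymethyl group equatorially with useful selectivity, and the termination may give endocyclic alkene isomers. Fallback, setting out from 35: a cationic cyclization with MeAlCl2 in CH2Cl2 at −78 °C opens the epoxide with inversion (the E substituent becomes equatorial) and, with capture of the C8' cation by the neighbouring acetate, should give after work-up the 3',8'-diol monoacetate F5. Selective thioacylation of the secondary hydroxyl gives the thionocarbonate F6, and Bu3SnH gives the tertiary alcohol F7. Dehydration of the equatorial tertiary alcohol with SOCl2 and pyridine at −78 °C should give the exocyclic alkene, and the route is rejoined at 38.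

3. Step 19. Orientation ("ortho" against "para") with a diene that carries substituents on C12 and C13, diene-face selection under catalyst control, and acid-induced migration of the exocyclic alkenes may all erode the step. Fallback, setting out from 26: iminium-ion catalysis with acrolein and the appropriate enantiomer of 5-benzyl-2,2,3-trimethylimidazolidin-4-one hydrochloride in aqueous acetonitrile should give the cis aldehyde F4 under milder, non-Lewis-acidic conditions. Ohira–Bestmann homologation (dimethyl (1-diazo-2-oxopropyl)phosphonate, K2CO3, MeOH, 0 °C) converts it into the alkyne, and the route is rejoined at 29.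

Further compounds
F1 | step 12 | cis-fused bicyclic lactone bis-acetal (ring A closed, C6 = CH2, arms as dimethyl acetals) | COC(OC)CC(CC(OC)OC)[C@@]1(C)CCC[C@@](COC2=O)(C(=O)OC)[C@@H]1C2
F2 | step 12 | α-bromo lactone from F1 (bromine on C6) | COC(OC)CC(CC(OC)OC)[C@@]1(C)CCC[C@@](COC2=O)(C(=O)OC)[C@@H]1C2Br
F3 | step 12 | bromo dialdehyde from F2 | O=CCC(CC=O)[C@@]1(C)CCC[C@@](COC2=O)(C(=O)OC)[C@@H]1C2Br
F5 | step 25 | unit-2 decalin 3',8'-diol 11'-acetate (8'-OH equatorial, 4'-CH2OSi-t-BuMe2 equatorial) | CC(=O)OC[C@@H]1[C@@](C)(O)CC[C@H]2[C@@]1(C)CC[C@@H](O)[C@]2(C)CO[Si](C)(C)C(C)(C)C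
F6 | step 25 | 3'-O-(phenoxythiocarbonyl) derivative of F5 | CC(=O)OC[C@@H]1[C@@](C)(O)CC[C@H]2[C@@]1(C)CC[C@@H](OC(=S)Oc3ccccc3)[C@]2(C)CO[Si](C)(C)C(C)(C)C
F7 | step 25 | 3'-deoxy-8'-ol from F6 | CC(=O)OC[C@@H]1[C@@](C)(O)CC[C@H]2[C@@]1(C)CCC[C@]2(C)CO[Si](C)(C)C(C)(C)C
F4 | step 19 | cis aldehyde (as 27 with formyl on C14') | C=C1C[C@H](C[C@@H]2C(C)=CCC[C@@H]2C=O)[C@@]2(C)CCC[C@@](C)(C(=O)OC)[C@@H]2C1
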